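The eleven-membered carbocycle is disconnected at C7–C8 (ring numbering of the final ester: C1 carbinol, C2 gem-dimethyl, C3=C4, C5 methylidene carbon, C8=C9), the sp3–sp2 bond between a ring CH2 and the vinylic CH of the E-trisubstituted alkene. The key step exploits that C7 is insulated from the C3=C4/C5 diene by C6 and so supports a primary organozinc, while C8 can carry an E-vinyl iodide of fixed geometry: chemoselective zinc insertion and intramolecular Negishi coupling close the ring in one operation with retention. The precursor is an acyclic diiodide already holding the (R)-aryl ester, quaternary carbon and diene, assembled by Brown reverse prenylation, Heck coupling and carboalumination.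

Key step: step 8

Step 1
Reactants: 1 5-(trimethylsilyl)pent-4-yn-1-ol
Product: 2 5-(trimethylsilyl)pent-4-ynal
Conditions: TEMPO (10 mol %), PhI(OAc)2, CH2Cl2, rt
Reagents that add atoms: none
Why: Oxoammonium-mediated (TEMPO/PhI(OAc)2) oxidation of a primary alcohol stops at the aldehyde and tolerates the silyl-capped alkyne.

Step 2
Reactants: 2 5-(trimethylsilyl)pent-4-ynal; 3 prenylmagnesium chloride
Product: 6 (4R)-3,3-dimethyl-8-(trimethylsilyl)oct-1-en-7-yn-4-ol, via prenylborane 4 (not isolated), via borinate ester 5 (not isolated)
Conditions: 3, (−)-Ipc2BOMe [from (+)-α-pinene], Et2O, −78 → 0 °C; then 2, −78 °C; NaBO3·4H2O, THF/H2O, rt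
Reagents that add atoms: none
Why: Brown asymmetric allylboration in its reverse-prenylation mode: the prenylborane adds at its γ-carbon through a closed chair six-membered transition state to the Si face of the aldehyde under control of the (+)-α-pinene-derived isopinocampheyl groups, which forms the quaternary C(CH3)2 carbon and should set the (R)-carbinol.

Step 3
Reactants: 6 (4R)-3,3-dimethyl-8-(trimethylsilyl)oct-1-en-7-yn-4-ol; 7 3-bromobut-3-en-1-ol
Product: 8 (4E,7R)-6,6-dimethyl-3-methylidene-11-(trimethylsilyl)undec-4-en-10-yne-1,7-diol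
Conditions: Pd(OAc)2 (5 mol %), P(o-tol)3 (12 mol %), Et3N, MeCN, 80 °C
Reagents that add atoms: none
Why: Mizoroki–Heck reaction: the alkenylpalladium bromide formed from 7 should insert the monosubstituted alkene of 6 with carbon delivery to the terminal CH2, and syn β-hydride elimination, possible only toward the new bond because the other neighbour is quaternary, should give the E-configured 2-substituted 1,3-diene, the silyl cap keeping the alkyne out of competing coupling.

Step 4
Reactants: 8 (4E,7R)-6,6-dimethyl-3-methylidene-11-(trimethylsilyl)undec-4-en-10-yne-1,7-diol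
Product: 9 (4E,7R)-6,6-dimethyl-3-methylideneundec-4-en-10-yne-1,7-diol
Conditions: K2CO3, MeOH, rt
Reagents that add atoms: none
Why: Methoxide-induced protodesilylation of the alkynylsilane frees the terminal alkyne, while the diene, both hydroxyls and the stereocentre are inert.

Step 5
Reactants: 9 (4E,7R)-6,6-dimethyl-3-methylideneundec-4-en-10-yne-1,7-diol
Product: 11 (4E,7R,10E)-11-iodo-6,6,10-trimethyl-3-methylideneundeca-4,10-diene-1,7-diol, via alkenylalane 10 (not isolated)
Conditions: AlMe3 (5 equiv), Cp2ZrCl2 (0.5 equiv), CH2Cl2, 0 °C → rt; then I2, THF, −30 → 0 °C; aq. potassium sodium tartrate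
Reagents that add atoms: trimethylaluminium, C[Al](C)C; iodine, II
Why: Negishi carboalumination: zirconocene-catalysed syn-addition of CH3–Al across the terminal alkyne places methyl on the internal and aluminium on the terminal carbon (both hydroxyls being masked in situ as dimethylaluminium alkoxides and the less reactive 1,3-diene left alone), and iodinolysis of the C–Al bond with retention should give the E-trisubstituted vinyl iodide.

Step 6
Reactants: 11 (4E,7R,10E)-11-iodo-6,6,10-trimethyl-3-methylideneundeca-4,10-diene-1,7-diol
Product: 12 (1E,5R,7E)-1,11-diiodo-2,6,6-trimethyl-9-methylideneundeca-1,7-dien-5-ol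
Conditions: PPh3, I2, imidazole, CH2Cl2, 0 °C
Reagents that add atoms: iodine, II
Why: Appel reaction: only the unhindered primary alcohol forms an alkoxyphosphonium ion that iodide can displace (SN2), the neopentyl-type secondary carbinol next to the quaternary carbon being too hindered, so the stereocentre is untouched.

Step 7
Reactants: 12 (1E,5R,7E)-1,11-diiodo-2,6,6-trimethyl-9-methylideneundeca-1,7-dien-5-ol; 13 4-acetoxy-3-methoxybenzoic acid
Product: 15 (1E,5R,7E)-1,11-diiodo-2,6,6-trimethyl-9-methylideneundeca-1,7-dien-5-yl 4-acetoxy-3-methoxybenzoate, via mixed anhydride 14 (not isolated)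
Conditions: 13, 2,4,6-trichlorobenzoyl chloride, Et3N, toluene, rt; then 12, DMAP, toluene, rt → 40 °C
Reagents that add atoms: none
Why: Yamaguchi esterification: DMAP opens the mixed anhydride at the less hindered aroyl carbonyl and the acylpyridinium acylates the hindered secondary alcohol with retention because the carbinol C–O bond is not broken, while amine alkylation by the primary iodide should be negligible in toluene.

Step 8
Reactants: 15 (1E,5R,7E)-1,11-diiodo-2,6,6-trimethyl-9-methylideneundeca-1,7-dien-5-yl 4-acetoxy-3-methoxybenzoate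
Product: 17 (1R,3E,8E)-2,2,9-trimethyl-5-methylidenecycloundeca-3,8-dien-1-yl 4-acetoxy-3-methoxybenzoate, via alkylzinc iodide 16 (not isolated)
Conditions: Zn dust (activated with BrCH2CH2Br and Me3SiCl), THF, 35 °C, decant; then syringe-pump addition to PdCl2(dppf) (10 mol %), THF/NMP, 50 °C, final 2 mM
Reagents that add atoms: none
Why: Activated zinc should insert only into the primary C(sp3)–I bond (alkenyl iodides are inert to zinc dust in THF at this temperature) to give homoallylic zinc iodide 16; on slow addition to the catalyst, zerovalent palladium adds oxidatively to the C(sp2)–I bond, the tethered alkylzinc transmetalates and reductive elimination forms the C7–C8 bond. The closest known reaction type is the Negishi coupling of primary alkylzinc halides with (E)-alkenyl iodides, run here intramolecularly in the manner of B-alkyl Suzuki–Miyaura macrocyclisations of (E)-2-methyl-1-iodoalkenes. The eleven-membered ring is closed end to end by C(sp3)–C(sp2) reductive elimination from a twelve-membered palladacycle of divalent palladium, with the gem-dimethyl group and the two E-alkenes limiting the conformational freedom of the chain. No stereocentre is created: the (R)-carbinol is remote and untouched, and the E-geometry at C8=C9 is retained because oxidative addition and reductive elimination at an alkenyl carbon are stereoretentive. The step needs chemoselectivity between the two C–I bonds (secured by the order zinc first, palladium second), ring closure over oligomerisation (secured by syringe-pump addition to millimolar concentration) and reductive elimination over β-hydride elimination (secured by the wide-bite-angle dppf ligand).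

Step 9
Reactants: 17 (1R,3E,8E)-2,2,9-trimethyl-5-methylidenecycloundeca-3,8-dien-1-yl 4-acetoxy-3-methoxybenzoate
Product: 18 (1R,3E,8E)-2,2,9-trimethyl-5-methylidenecycloundeca-3,8-dien-1-yl 4-hydroxy-3-methoxybenzoate
Conditions: K2CO3 (0.2 equiv), MeOH, 0 °C
Reagents that add atoms: none
Why: Base-catalysed methanolysis cleaves the activated phenolic acetate much faster than the hindered, electron-rich benzoate of the secondary alcohol, so the free phenol of the target should be released without touching the ring ester or the stereocentre.

Compound list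
1 | 5-(trimethylsilyl)pent-4-yn-1-ol | C[Si](C)(C)C#CCCCO | starting material
2 | 5-(trimethylsilyl)pent-4-ynal | C[Si](C)(C)C#CCCC=O | intermediate
3 | prenylmagnesium chloride, (3-methylbut-2-en-1-yl)magnesium chloride | CC(C)=CC[Mg]Cl | starting material
4 | B-(3-methylbut-2-en-1-yl)diisopinocampheylborane, isopinocampheyl groups from (+)-α-pinene (not isolated) | CC(C)=CCB([C@H]1[C@H](C)[C@H]2C[C@@H](C1)C2(C)C)[C@H]1[C@H](C)[C@H]2C[C@@H](C1)C2(C)C | intermediate
5 | (4R)-3,3-dimethyl-8-(trimethylsilyl)oct-1-en-7-yn-4-yl diisopinocampheylborinate (not isolated) | C[Si](C)(C)C#CCC[C@@H](OB([C@H]1[C@H](C)[C@H]2C[C@@H](C1)C2(C)C)[C@H]1[C@H](C)[C@H]2C[C@@H](C1)C2(C)C)C(C)(C)C=C | intermediate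
6 | (4R)-3,3-dimethyl-8-(trimethylsilyl)oct-1-en-7-yn-4-ol | C=CC(C)(C)[C@H](O)CCC#C[Si](C)(C)C | intermediate
7 | 3-bromobut-3-en-1-ol | OCCC(Br)=C | starting material
8 | (4E,7R)-6,6-dimethyl-3-methylidene-11-(trimethylsilyl)undec-4-en-10-yne-1,7-diol | OCCC(=C)/C=C/C(C)(C)[C@H](O)CCC#C[Si](C)(C)C | intermediate
9 | (4E,7R)-6,6-dimethyl-3-methylideneundec-4-en-10-yne-1,7-diol | OCCC(=C)/C=C/C(C)(C)[C@H](O)CCC#C | intermediate
10 | (E)-alkenyl(dimethyl)alane from syn-methylalumination of 9, both hydroxyls as dimethylaluminium alkoxides (not isolated) | C[Al](C)OCCC(=C)/C=C/C(C)(C)[C@H](O[Al](C)C)CC/C(C)=C/[Al](C)C | intermediate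
11 | (4E,7R,10E)-11-iodo-6,6,10-trimethyl-3-methylideneundeca-4,10-diene-1,7-diol | OCCC(=C)/C=C/C(C)(C)[C@H](O)CC/C(C)=C/I | intermediate
12 | (1E,5R,7E)-1,11-diiodo-2,6,6-trimethyl-9-methylideneundeca-1,7-dien-5-ol | ICCC(=C)/C=C/C(C)(C)[C@H](O)CC/C(C)=C/I | intermediate
13 | 4-acetoxy-3-methoxybenzoic acid | CC(=O)Oc1ccc(cc1OC)C(O)=O | starting material
14 | 4-acetoxy-3-methoxybenzoic 2,4,6-trichlorobenzoic anhydride (not isolated) | CC(=O)Oc1ccc(cc1OC)C(=O)OC(=O)c1c(Cl)cc(Cl)cc1Cl | intermediate
15 | (1E,5R,7E)-1,11-diiodo-2,6,6-trimethyl-9-methylideneundeca-1,7-dien-5-yl 4-acetoxy-3-methoxybenzoate | ICCC(=C)/C=C/C(C)(C)[C@H](OC(=O)c1ccc(OC(C)=O)c(OC)c1)CC/C(C)=C/I | intermediate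
16 | (4E,7R,10E)-7-[(4-acetoxy-3-methoxybenzoyl)oxy]-11-iodo-6,6,10-trimethyl-3-methylideneundeca-4,10-dien-1-ylzinc iodide (not isolated) | I[Zn]CCC(=C)/C=C/C(C)(C)[C@H](OC(=O)c1ccc(OC(C)=O)c(OC)c1)CC/C(C)=C/I | intermediate
17 | (1R,3E,8E)-2,2,9-trimethyl-5-methylidenecycloundeca-3,8-dien-1-yl 4-acetoxy-3-methoxybenzoate | C=C1/C=C/C(C)(C)[C@H](OC(=O)c2ccc(OC(C)=O)c(OC)c2)CC/C(C)=C/CC1 | intermediate
18 | (1R,3E,8E)-2,2,9-trimethyl-5-methylidenecycloundeca-3,8-dien-1-yl 4-hydroxy-3-methoxybenzoate | C=C1/C=C/C(C)(C)[C@H](OC(=O)c2ccc(O)c(OC)c2)CC/C(C)=C/CC1 | target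

Total step count: 9. Longest linear sequence: 9 steps (1 → 18); compounds 3, 7 and 13 enter as purchased materials.

Steps most likely to fail

Step 8 (key step). The ring closure may lose material to intermolecular transmetalation (oligomers), to protodezincation of the organozinc before it meets the catalyst, or to β-hydride elimination at the alkylpalladium stage. The fallback sets out from 15 and comes back at 17 without a preformed organozinc: nickel-catalysed reductive cross-electrophile coupling (NiI2, 4,4'-di-tert-butyl-2,2'-bipyridine, Mn powder, NaI, DMA, 40 °C, 2 mM). There the alkenyl iodide adds to low-valent nickel and the alkyl iodide is engaged at the same metal by halogen-atom abstraction and radical rebound, so both ends are activated in one pot. It makes no new compound (F0).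

Step 3. The Heck coupling may suffer from slow insertion of the hindered alkene, from competing carbopalladation of the silylalkyne, or from a second vinylation of the product diene. The fallback sets out from 6 and comes back at 8, building the diene by olefination and cross-coupling instead. Ozonolysis of the terminal alkene (O3, CH2Cl2/MeOH, −78 °C; Me2S) should give (3R)-3-hydroxy-2,2-dimethyl-7-(trimethylsilyl)hept-6-ynal F1. Takai-type boryl olefination (CrCl2, Cl2CHBpin, LiI, THF, rt) should give (1E,4R)-3,3-dimethyl-1-(4,4,5,5-tetramethyl-1,3,2-dioxaborolan-2-yl)-8-(trimethylsilyl)oct-1-en-7-yn-4-ol F2. Suzuki–Miyaura coupling of F2 with 7 (Pd(PPh3)4, K3PO4, THF/H2O, rt) should then form the C4–C5 bond of the diene with retention of the E-geometry and return 8.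

Step 5. The carboalumination may be eroded by regioisomeric methylalumination, by carbometalation of the 1,3-diene, or by iodine addition to the diene during iodinolysis. The fallback sets out from 9 and comes back at 11 by stoichiometric syn-carbocupration. Both hydroxyls are first deprotonated with MeMgBr, then MeCu·MgBr2·SMe2 (from MeMgBr and CuBr·SMe2, Et2O/Me2S, −25 °C) should add across the terminal alkyne to give the (E)-2-methylalkenylcopper bis(bromomagnesium alkoxide) F3 (not isolated). Iodinolysis (I2, −50 → 0 °C) with retention should give 11.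

Further compounds
F0 | step 8 | none | none
F1 | step 3 | (3R)-3-hydroxy-2,2-dimethyl-7-(trimethylsilyl)hept-6-ynal | O=CC(C)(C)[C@H](O)CCC#C[Si](C)(C)C
F2 | step 3 | (1E,4R)-3,3-dimethyl-1-(4,4,5,5-tetramethyl-1,3,2-dioxaborolan-2-yl)-8-(trimethylsilyl)oct-1-en-7-yn-4-ol | CC1(C)OB(OC1(C)C)/C=C/C(C)(C)[C@H](O)CCC#C[Si](C)(C)C
F3 | step 5 | (E)-2-methylalkenylcopper bis(bromomagnesium alkoxide) from syn-methylcupration of 9 | [Cu]/C=C(\C)CC[C@@H](O[Mg]Br)C(C)(C)/C=C/C(=C)CCO[Mg]Br
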